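The enone ring is disconnected at C1–C2. Its precursor is a bicyclo[4.1.1]octane in which the two one-carbon bridges, C11 and C4, stand 1,3 across the cyclobutane C10–C11–C5–C4 and carry, on the face away from the seven-membered ring, a formyl group and an isopropenyl group. This rigid cis-1,3 arrangement holds C1 and C2 within bonding distance, so one Me2AlCl-promoted type 2 carbonyl-ene reaction forms C1–C2, closes the six-membered ring and leaves a C1 carbinol and a C3 exo-methylene, which are then oxidised and conjugated. The cyclobutane comes from a bicyclobutane; C9 and C7 are relayed from the quaternary centre C10.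

Key step: step 16

Remarks on the chemistry
- Longipinane numbering is used for every intermediate (C1 carbonyl carbon, C2=C3, C4 and C11 the one-carbon bridges, C5 and C10 the bridgeheads, C6 the gem-dimethyl carbon, C7 and C9 the oxygenated carbons). "Anti" means on the cyclobutane face away from the C9–C8–C7–C6 bridge, "syn" toward it. TBS = tert-butyldimethylsilyl.
- Eucarvone is achiral, so either enantiomer of carvone serves.
- Assumption: a nucleophile opens a bicyclobutane bridgehead with inversion, which would place a group added directly at C4 syn. The isopropenyl group is therefore introduced through the planar C4 radical (steps 13 and 14).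

Step 1
Reactants: 1 (R)-(−)-carvone
Product: 3 eucarvone (2,6,6-trimethylcyclohepta-2,4-dien-1-one), via carvone hydrobromide 2 (not isolated)
Conditions: HBr, AcOH, 5 °C; then KOH, MeOH, reflux
Reagents that add atoms: none
Why: Markovnikov addition of HBr to the isopropenyl group, base-induced 1,3-elimination to the bicyclic carenone and opening of its cyclopropane through the dienolate (the classical carvone-to-eucarvone ring expansion) give the achiral dienone, so the stereocentre of 1 is lost without consequence.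

Step 2
Reactants: 3 eucarvone
Product: 5 2,6,6-trimethylcyclohepta-1,3-dien-1-yl acetate, via lithium dienolate 4 (not isolated)
Conditions: Li, NH3/THF, t-BuOH (1 equiv), −78 °C; NH3 removed; Ac2O, THF, −78 to 0 °C
Reagents that add atoms: acetic anhydride, CC(=O)OC(C)=O
Why: Dissolving-metal (Birch-type) reduction of the linear dienone adds two electrons and one proton at the δ-carbon C7, leaving the conjugated lithium dienolate regiospecifically, and acetic anhydride traps it on oxygen (reductive enolate trapping).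

Step 3
Reactants: 5 2,6,6-trimethylcyclohepta-1,3-dien-1-yl acetate; 6 tert-butyl iodoacetate
Product: 8 tert-butyl 2-[(1R)-1,5,5-trimethyl-7-oxocyclohept-2-en-1-yl]acetate, via tributyltin dienolate 7 (not isolated)
Conditions: Bu3SnOMe, 60 °C (−MeOAc); then 6, Cr(salen)Cl (5 mol %; salen = N,N'-bis(3,5-di-tert-butylsalicylidene)-trans-cyclohexane-1,2-diamine dianion), benzene, 0 °C
Reagents that add atoms: tert-butyl iodoacetate (6), CC(C)(C)OC(=O)CI
Why: Acetate–tin exchange gives the tributyltin dienolate, whose α-carbon C10 is alkylated by the iodoacetate under the chiral chromium–salen Lewis acid (catalytic enantioselective alkylation of tin enolates), which creates the C10 quaternary centre; the catalyst enantiomer that delivers (R)-8 is used.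

Step 4
Reactants: 8 tert-butyl 2-[(1R)-1,5,5-trimethyl-7-oxocyclohept-2-en-1-yl]acetate
Product: 9 tert-butyl 2-[(1R)-1,4,4-trimethyl-2-(trifluoromethylsulfonyloxy)cyclohepta-2,6-dien-1-yl]acetate
Conditions: KN(SiMe3)2, THF, −78 °C; PhNTf2
Reagents that add atoms: N-phenylbis(trifluoromethanesulfonimide), O=S(=O)(N(c1ccccc1)S(=O)(=O)C(F)(F)F)C(F)(F)F
Why: Only C5 can be enolised because C10 is quaternary, and the potassium enolate is sulfonylated on oxygen by PhNTf2 (enol triflate formation).

Step 5
Reactants: 9 the C4 enol triflate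
Product: 10 tert-butyl 2-[(1R)-1,4,4-trimethylcyclohepta-2,6-dien-1-yl]acetate
Conditions: Pd(OAc)2 (5 mol %), PPh3, Bu3N, HCO2H, DMF, 60 °C
Reagents that add atoms: none
Why: Oxidative addition of the alkenyl triflate to zerovalent palladium, formate exchange, loss of CO2 and reductive elimination replace the triflate by hydrogen (palladium-catalysed formate reduction), which leaves the C4=C5 alkene.

Step 6
Reactants: 10 tert-butyl 2-[(1R)-1,4,4-trimethylcyclohepta-2,6-dien-1-yl]acetate
Product: 12 tert-butyl 2-[(1S)-1,4,4-trimethyl-5-oxocyclohepta-2,6-dien-1-yl]acetate (C7 ketone conjugated with C8=C9), via C7 allylic alcohol 11 (not isolated)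
Conditions: SeO2 (0.5 equiv), t-BuOOH, CH2Cl2, rt; crude product, Dess–Martin periodinane, NaHCO3, CH2Cl2
Reagents that add atoms: tert-butyl hydroperoxide, CC(C)(C)OO; selenium dioxide, O=[Se]=O
Why: C7 is the only allylic C–H position of 10, and the ene/[2,3]-sigmatropic sequence of selenium dioxide returns oxygen to the carbon that loses hydrogen (catalytic SeO2 allylic hydroxylation), so Dess–Martin oxidation of the crude alcohol gives the C7 ketone conjugated with C8=C9.

Step 7
Reactants: 12 the enone tert-butyl ester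
Product: 14 (3aS,8aR)-3a,6,6-trimethyl-3,3a,8,8a-tetrahydro-2H-cyclohepta[b]furan-2,7(6H)-dione (cis-fused γ-lactone, lactone oxygen on C9, ketone at C7), via enone acid 13 (not isolated)
Conditions: CF3CO2H, CH2Cl2, 0 °C to rt; then TsOH (cat.), toluene, 50 °C
Reagents that add atoms: none
Why: Acidolysis of the tert-butyl ester releases isobutene, and the free acid adds 5-exo to C9 of the acid-activated enone (intramolecular oxa-Michael lactonisation); the two-atom tether reaches C9 only on its own face, so the C9–O bond is set cis to C11.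

Step 8
Reactants: 14 the keto lactone
Product: 15 (3aS,7R,8aR)-7-hydroxy-3a,6,6-trimethyl-3,3a,6,7,8,8a-hexahydro-2H-cyclohepta[b]furan-2-one (C7–OH trans to the C9 oxygen)
Conditions: (S)-2-methyl-CBS-oxazaborolidine (20 mol %), catecholborane, toluene, −78 °C
Reagents that add atoms: none
Why: Corey–Bakshi–Shibata reduction: the ketone binds with quaternary C6 as the large and C8H2 as the small group, so the (S)-catalyst delivers hydride to give the (7R)-alcohol trans to the C9 oxygen, and material from the minor enantiomer of 8 becomes a separable cis diastereomer.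

Step 9
Reactants: 15 the hydroxy lactone
Product: 18 2-[(1S,5R,7R)-5,7-bis(TBSO)-1,4,4-trimethylcyclohept-2-en-1-yl]acetic acid, via dihydroxy carboxylate 16 (not isolated), via tris-silyl compound 17 (not isolated)
Conditions: LiOH, THF/H2O, rt, evaporate; TBSOTf, 2,6-lutidine, CH2Cl2, 0 °C to rt; K2CO3, MeOH/H2O, then pH 5
Reagents that add atoms: lithium hydroxide, [Li+].[OH-]; tert-butyldimethylsilyl trifluoromethanesulfonate, CC(C)(C)[Si](C)(C)OS(=O)(=O)C(F)(F)F
Why: Saponification opens the γ-lactone, excess TBSOTf silylates the carboxylate and both hindered secondary alcohols before relactonisation, and carbonate methanolysis cleaves only the silyl ester (standard lactone to silyloxy acid sequence), with no change at any stereocentre.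

Step 10
Reactants: 18 the bis-TBS acid
Product: 19 methyl 2-[(1S,5R,7R)-5,7-bis(TBSO)-1,4,4-trimethylcyclohept-2-en-1-yl]acetate (C9–OTBS cis to the acetate arm, C7–OTBS trans to it)
Conditions: MeI, K2CO3, DMF, rt
Reagents that add atoms: iodomethane, CI
Why: SN2 methylation of the potassium carboxylate gives the methyl ester needed as carbene acceptor group.

Step 11
Reactants: 19 the bis-TBS methyl ester
Product: 21 methyl 2-diazo-2-[5,7-bis(TBSO)-1,4,4-trimethylcyclohept-2-en-1-yl]acetate (ring stereocentres as in 19), via trifluoroacetyl ester 20 (not isolated)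
Conditions: LiN(SiMe3)2, THF, −78 °C; CF3CO2CH2CF3; then MsN3, Et3N, H2O, MeCN, rt
Reagents that add atoms: methanesulfonyl azide, CS(=O)(=O)N=[N+]=[N-]
Why: Claisen trifluoroacetylation of the lithium ester enolate activates C11 for Regitz diazo transfer from mesyl azide, and cleavage of the trifluoroacetyl group as its sulfonamide leaves the α-diazo ester (deacylative diazo transfer).

Step 12
Reactants: 21 the diazo ester
Product: 22 2,4-bridged bicyclobutane methyl ester (tricyclo[5.1.0.0(2,8)]octane; central bond C11–C4, CO2Me on bridgehead C11, methyl on wing carbon C10, wing carbons C10 and C5 joined on the concave face by C9(OTBS)–C8–C7(OTBS)–C6(CH3)2)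
Conditions: Rh2(NHCOCH3)4 (1 mol %), CH2Cl2, 40 °C, slow addition of 21
Reagents that add atoms: none
Why: Rhodium-carbene formation and intramolecular cyclopropanation of the adjacent C4=C5 bond (bicyclobutanation of an α-allyl diazo ester) form C11–C4 and C11–C5; C11 has no β-hydrogen to migrate, its one-atom link to C10 lets it reach only one alkene face, which fixes C5 and C4 with the C9–C6 chain on the concave side, and the carboxamidate ligands favour alkene addition over C–H insertion.

Step 13
Reactants: 22 the bicyclobutane ester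
Product: 23 methyl 2,4-bis(TBSO)-8-iodo-1,5,5-trimethylbicyclo[4.1.1]octane-7-carboxylate (iodine on C4 syn, CO2Me on C11 syn)
Conditions: LiI, AcOH, THF, 0 °C to rt
Reagents that add atoms: lithium iodide, [Li+].[I-]
Why: Iodide adds to the strained central bond at C4, β to the ester, with inversion and acetic acid protonates the ester enol on the open anti face (hydrohalogenation of a bicyclobutane-1-carboxylate), which cleaves C11–C4 to the cyclobutane; both new centres are reset later.

Step 14
Reactants: 23 the C4 iodide; 24 isopropenylmagnesium bromide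
Product: 25 methyl 2,4-bis(TBSO)-1,5,5-trimethyl-8-(prop-1-en-2-yl)bicyclo[4.1.1]octane-7-carboxylate (isopropenyl on C4 anti, CO2Me on C11 syn)
Conditions: Fe(acac)3 (10 mol %), TMEDA, THF, 0 °C, slow addition of 24
Reagents that add atoms: isopropenylmagnesium bromide (24), C=C(C)[Mg]Br
Why: Iron-catalysed Kumada-type alkyl–alkenyl coupling runs through the planar C4 cyclobutyl radical, which should be captured on the face away from the seven-membered ring because the other face is shielded by a C6 methyl group and the C9–C6 bridge, so the isopropenyl group ends up anti; β-hydrogen loss is impossible since C10 is quaternary and C5 is a bridgehead.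

Step 15
Reactants: 25 the isopropenyl ester
Product: 27 2,4-bis(TBSO)-1,5,5-trimethyl-8-(prop-1-en-2-yl)bicyclo[4.1.1]octane-7-carbaldehyde with the formyl group on C11 anti and the isopropenyl group on C4 anti, via syn aldehyde 26 (not isolated)
Conditions: i-Bu2AlH, CH2Cl2, −78 °C; aq. KNaC4H4O6; then DBU (0.2 equiv), CH2Cl2, rt
Reagents that add atoms: none
Why: Partial reduction of the hindered methyl ester stops at the aluminium hemiacetal at −78 °C (ester-to-aldehyde reduction), and DBU then equilibrates the enolisable C11 centre toward the epimer with the formyl group anti, where it avoids the C9 silyloxy group and the C6 methyl group.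

Step 16
Reactants: 27 the anti,anti formyl isopropenyl bicyclo[4.1.1]octane
Product: 28 tricyclic C1 alcohol with a C3 exocyclic methylene (7,9-bis(TBSO)longipin-3(15)-en-1-ol, hydroxyl on the side away from the C10 methyl)
Conditions: Me2AlCl (1.5 equiv), CH2Cl2, −78 to −20 °C
Reagents that add atoms: none
Why: Me2AlCl coordinates the aldehyde oxygen and the terminal carbon C2 of the isopropenyl group attacks C1 while one hydrogen of the allylic methyl group passes to oxygen through a six-membered transition state, the aluminium reagent also scavenging the proton so that no free C3 cation need form. The closest known reaction type is the Lewis-acid-promoted type 2 intramolecular carbonyl-ene cyclisation of aldehydes onto 1,1-disubstituted alkenes, which gives 3-methylenecycloalkanols. The six-membered ring C11–C1–C2–C3–C4–C10 closes by C1–C2 bond formation, exo with respect to the carbonyl group, as a bridge across the two one-carbon bridges of the bicyclo[4.1.1]octane. The new stereocentre C1 is controlled by the cyclic transition state, in which the aluminium-bound oxygen points away from the C10 methyl group, and it is removed by oxidation in the next step. The step needs transfer of a methyl hydrogen and not the C4 hydrogen, which is secured because a C3=C4 alkene would sit at a bridgehead, and it needs the C11 epimer with the formyl group anti, which the preceding equilibration supplies and which alone can reach the alkene.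

Step 17
Reactants: 28 the C1 alcohol
Product: 29 7,9-bis(TBSO)longipin-3(15)-en-1-one (β,γ-unsaturated ketone)
Conditions: Dess–Martin periodinane, NaHCO3, CH2Cl2, 0 °C to rt
Reagents that add atoms: none
Why: Dess–Martin oxidation converts the secondary homoallylic alcohol into the ketone under buffered conditions that leave the silyl ethers and the exocyclic alkene untouched.

Step 18
Reactants: 29 the β,γ-unsaturated ketone
Product: 30 7,9-bis(TBSO)longipin-2-en-1-one
Conditions: DBU, CH2Cl2, rt
Reagents that add atoms: none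
Why: DBU deprotonates C2 and the dienolate is reprotonated at the exocyclic CH2, which moves the alkene into conjugation as the more stable trisubstituted C2=C3 enone (base-mediated alkene isomerisation); C11 cannot epimerise because its enolate would be a bridgehead alkene.

Step 19
Reactants: 30 the bis-TBS enone
Product: 31 7,9-dihydroxylongipin-2-en-1-one
Conditions: Bu4NF, THF, rt to 45 °C
Reagents that add atoms: none
Why: Fluoride cleaves both Si–O bonds (desilylation); the enone has no β-leaving group and the carbinol centres are not touched.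

Step 20
Reactants: 31 the diol; 32 3-methylbut-2-enoyl chloride
Product: 33 the target, (4R,5S,7R,9R,10R,11R)-7,9-bis(3-methylbut-2-enoyloxy)longipin-2-en-1-one
Conditions: 32 (4 equiv), pyridine, DMAP, CH2Cl2, 0 °C to rt
Reagents that add atoms: 3-methylbut-2-enoyl chloride (32), CC(C)=CC(=O)Cl
Why: DMAP-catalysed acylation of both secondary alcohols through the acylpyridinium ion, run without a strong amine base so that the enoyl group is not deconjugated via its vinylketene, retains the configuration at C7 and C9.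

Compound list
1 | (R)-(−)-carvone | CC1=CC[C@H](CC1=O)C(C)=C | starting material
2 | carvone hydrobromide, (5R)-5-(2-bromopropan-2-yl)-2-methylcyclohex-2-en-1-one | CC1=CC[C@H](CC1=O)C(C)(C)Br | intermediate (not isolated)
3 | eucarvone, 2,6,6-trimethylcyclohepta-2,4-dien-1-one | CC1=CC=CC(C)(C)CC1=O | intermediate
4 | lithium 2,6,6-trimethylcyclohepta-1,3-dien-1-olate | [Li+].[O-]C1=C(C)C=CCC(C)(C)C1 | intermediate (not isolated)
5 | 2,6,6-trimethylcyclohepta-1,3-dien-1-yl acetate | CC(=O)OC1=C(C)C=CCC(C)(C)C1 | intermediate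
6 | tert-butyl iodoacetate | CC(C)(C)OC(=O)CI | starting material
7 | tributyl[(2,6,6-trimethylcyclohepta-1,3-dien-1-yl)oxy]stannane | CCCC[Sn](CCCC)(CCCC)OC1=C(C)C=CCC(C)(C)C1 | intermediate (not isolated)
8 | tert-butyl 2-[(1R)-1,5,5-trimethyl-7-oxocyclohept-2-en-1-yl]acetate | CC(C)(C)OC(=O)C[C@]1(C)C=CCC(C)(C)CC1=O | intermediate
9 | tert-butyl 2-[(1R)-1,4,4-trimethyl-2-(trifluoromethylsulfonyloxy)cyclohepta-2,6-dien-1-yl]acetate | CC(C)(C)OC(=O)C[C@]1(C)C=CCC(C)(C)C=C1OS(=O)(=O)C(F)(F)F | intermediate
10 | tert-butyl 2-[(1R)-1,4,4-trimethylcyclohepta-2,6-dien-1-yl]acetate | CC(C)(C)OC(=O)C[C@]1(C)C=CCC(C)(C)C=C1 | intermediate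
11 | tert-butyl 2-[(1S)-5-hydroxy-1,4,4-trimethylcyclohepta-2,6-dien-1-yl]acetate (both C7 epimers) | CC(C)(C)OC(=O)C[C@]1(C)C=CC(O)C(C)(C)C=C1 | intermediate (not isolated)
12 | tert-butyl 2-[(1S)-1,4,4-trimethyl-5-oxocyclohepta-2,6-dien-1-yl]acetate | CC(C)(C)OC(=O)C[C@]1(C)C=CC(=O)C(C)(C)C=C1 | intermediate
13 | 2-[(1S)-1,4,4-trimethyl-5-oxocyclohepta-2,6-dien-1-yl]acetic acid | OC(=O)C[C@]1(C)C=CC(=O)C(C)(C)C=C1 | intermediate (not isolated)
14 | (3aS,8aR)-3a,6,6-trimethyl-3,3a,8,8a-tetrahydro-2H-cyclohepta[b]furan-2,7(6H)-dione | O=C1C[C@H]2OC(=O)C[C@@]2(C)C=CC1(C)C | intermediate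
15 | (3aS,7R,8aR)-7-hydroxy-3a,6,6-trimethyl-3,3a,6,7,8,8a-hexahydro-2H-cyclohepta[b]furan-2-one | O[C@@H]1C[C@H]2OC(=O)C[C@@]2(C)C=CC1(C)C | intermediate
16 | lithium 2-[(1S,5R,7R)-5,7-dihydroxy-1,4,4-trimethylcyclohept-2-en-1-yl]acetate | [Li+].O[C@@H]1C[C@@H](O)[C@@](C)(CC(=O)[O-])C=CC1(C)C | intermediate (not isolated)
17 | tert-butyldimethylsilyl 2-[(1S,5R,7R)-5,7-bis(TBSO)-1,4,4-trimethylcyclohept-2-en-1-yl]acetate | CC(C)(C)[Si](C)(C)O[C@@H]1C[C@@H](O[Si](C)(C)C(C)(C)C)[C@@](C)(CC(=O)O[Si](C)(C)C(C)(C)C)C=CC1(C)C | intermediate (not isolated)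
18 | 2-[(1S,5R,7R)-5,7-bis(TBSO)-1,4,4-trimethylcyclohept-2-en-1-yl]acetic acid | CC(C)(C)[Si](C)(C)O[C@@H]1C[C@@H](O[Si](C)(C)C(C)(C)C)[C@@](C)(CC(=O)O)C=CC1(C)C | intermediate
19 | methyl 2-[(1S,5R,7R)-5,7-bis(TBSO)-1,4,4-trimethylcyclohept-2-en-1-yl]acetate | CC(C)(C)[Si](C)(C)O[C@@H]1C[C@@H](O[Si](C)(C)C(C)(C)C)[C@@](C)(CC(=O)OC)C=CC1(C)C | intermediate
20 | methyl 4,4,4-trifluoro-3-oxo-2-[5,7-bis(TBSO)-1,4,4-trimethylcyclohept-2-en-1-yl]butanoate (ring stereocentres as in 19, C11 epimers) | CC(C)(C)[Si](C)(C)O[C@@H]1C[C@@H](O[Si](C)(C)C(C)(C)C)[C@@](C)(C(C(=O)C(F)(F)F)C(=O)OC)C=CC1(C)C | intermediate (not isolated)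
21 | methyl 2-diazo-2-[5,7-bis(TBSO)-1,4,4-trimethylcyclohept-2-en-1-yl]acetate (ring stereocentres as in 19) | CC(C)(C)[Si](C)(C)O[C@@H]1C[C@@H](O[Si](C)(C)C(C)(C)C)[C@@](C)(C(=[N+]=[N-])C(=O)OC)C=CC1(C)C | intermediate
22 | 2,4-bridged bicyclobutane methyl ester (central bond C11–C4, CO2Me on C11, C9–C6 chain on the concave face) | CC(C)(C)[Si](C)(C)O[C@@H]1C[C@@H](O[Si](C)(C)C(C)(C)C)[C@@]2(C)[C@]3(C(=O)OC)[C@H]2[C@@H]3C1(C)C | intermediate
23 | methyl 2,4-bis(TBSO)-8-iodo-1,5,5-trimethylbicyclo[4.1.1]octane-7-carboxylate (I on C4 syn, CO2Me on C11 syn) | CC(C)(C)[Si](C)(C)O[C@@H]1C[C@@H](O[Si](C)(C)C(C)(C)C)[C@@]2(C)[C@@H](C(=O)OC)[C@H]([C@H]2I)C1(C)C | intermediate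
24 | isopropenylmagnesium bromide | C=C(C)[Mg]Br | starting material
25 | methyl 2,4-bis(TBSO)-1,5,5-trimethyl-8-(prop-1-en-2-yl)bicyclo[4.1.1]octane-7-carboxylate (isopropenyl on C4 anti, CO2Me on C11 syn) | CC(C)(C)[Si](C)(C)O[C@@H]1C[C@@H](O[Si](C)(C)C(C)(C)C)[C@@]2(C)[C@@H](C(=O)OC)[C@H]([C@@H]2C(C)=C)C1(C)C | intermediate
26 | C11 epimer of 27 (formyl syn, isopropenyl anti) | CC(C)(C)[Si](C)(C)O[C@@H]1C[C@@H](O[Si](C)(C)C(C)(C)C)[C@@]2(C)[C@@H](C=O)[C@H]([C@@H]2C(C)=C)C1(C)C | intermediate (not isolated)
27 | 2,4-bis(TBSO)-1,5,5-trimethyl-8-(prop-1-en-2-yl)bicyclo[4.1.1]octane-7-carbaldehyde (formyl on C11 anti, isopropenyl on C4 anti) | CC(C)(C)[Si](C)(C)O[C@@H]1C[C@@H](O[Si](C)(C)C(C)(C)C)[C@@]2(C)[C@H](C=O)[C@H]([C@@H]2C(C)=C)C1(C)C | intermediate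
28 | 7,9-bis(TBSO)longipin-3(15)-en-1-ol (hydroxyl away from the C10 methyl) | CC(C)(C)[Si](C)(C)O[C@@H]1C[C@@H](O[Si](C)(C)C(C)(C)C)[C@@]2(C)[C@@H]3[C@@H](O)CC(=C)[C@H]2[C@@H]3C1(C)C | intermediate
29 | 7,9-bis(TBSO)longipin-3(15)-en-1-one | CC(C)(C)[Si](C)(C)O[C@@H]1C[C@@H](O[Si](C)(C)C(C)(C)C)[C@@]2(C)[C@@H]3C(=O)CC(=C)[C@H]2[C@@H]3C1(C)C | intermediate
30 | 7,9-bis(TBSO)longipin-2-en-1-one | CC(C)(C)[Si](C)(C)O[C@@H]1C[C@@H](O[Si](C)(C)C(C)(C)C)[C@@]2(C)[C@@H]3C(=O)C=C(C)[C@H]2[C@@H]3C1(C)C | intermediate
31 | 7,9-dihydroxylongipin-2-en-1-one | O[C@@H]1C[C@@H](O)[C@@]2(C)[C@@H]3C(=O)C=C(C)[C@H]2[C@@H]3C1(C)C | intermediate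
32 | 3-methylbut-2-enoyl chloride | CC(C)=CC(=O)Cl | starting material
33 | (4R,5S,7R,9R,10R,11R)-7,9-bis(3-methylbut-2-enoyloxy)longipin-2-en-1-one | CC(C)=CC(=O)O[C@@H]1C[C@@H](OC(=O)C=C(C)C)[C@@]2(C)[C@@H]3C(=O)C=C(C)[C@H]2[C@@H]3C1(C)C | target

Total step count: 20. Longest linear sequence: 20 steps (from carvone 1).

Steps most likely to fail

1. Step 12. The rhodium carbene may be diverted into insertion into the C7–H bond next to the silyl ether, or into dimerisation, before it adds to the doubly neopentyl C4=C5 alkene. The fallback builds the bicyclobutane without a carbene and sets out from ester 19. Epoxidation of C4=C5 with mCPBA on the face opposite the acetate arm would give the epoxy ester F1. LiN(i-Pr)2 would then close the cyclopropane by 3-exo attack of the C11 enolate on C4 to give the cyclopropyl carbinol F2. Mesylation (MsCl, Et3N) would give the mesylate F3. A second deprotonation at C11 with KN(SiMe3)2 would displace the C5 mesylate from the rear (1,3-elimination) and come back to the route at bicyclobutane 22.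

2. Step 14. Capture of the C4 radical may show poor facial selectivity, or the strained cyclobutyl radical may undergo β-scission before it is trapped. The fallback sets out from bicyclobutane 22 and installs the C3 unit as an epimerisable ketone. Homoconjugate addition of the cuprate from (1-ethoxyvinyl)lithium and CuBr·SMe2 would give the enol ether F4, with the new group syn through inversion. Aqueous oxalic acid would unmask the syn methyl ketone F5. DBU would epimerise the ketone α-carbon C4 to the anti methyl ketone F6, whose cis-1,3 partner on C11 is then hydrogen. Wittig methylenation with Ph3P=CH2 would come back to the route at ester 25.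

3. Step 16. Ionisation to the tertiary C3 cation with Wagner–Meerwein ring expansion of the cyclobutane, or transfer of a methyl group from aluminium to the aldehyde, may outrun the concerted ene closure. The fallback sets out from aldehyde 27 and forms the same C1–C2 bond by an aldol reaction. Ozonolysis (O3, then Me2S) of the isopropenyl group would give the keto aldehyde F7. Intramolecular aldol condensation (KOH, MeOH) between the acetyl methyl carbon C2 and the aldehyde carbon C1 would close the ring as the cyclohexenone F8 (C3 ketone, C1=C2). MeLi with CeCl3 would add to C3 to give the tertiary allylic alcohol F9. Oxidative 1,3-transposition with pyridinium chlorochromate, C5H5NH[CrO3Cl], would come back to the route at enone 30.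

Further compounds
F1 | step 12 | methyl 2-[5,7-bis(TBSO)-2,3-epoxy-1,4,4-trimethylcycloheptyl]acetate (C4–C5 epoxide trans to the acetate arm) | CC(C)(C)[Si](C)(C)O[C@@H]1C[C@@H](O[Si](C)(C)C(C)(C)C)[C@@](C)(CC(=O)OC)[C@@H]2O[C@@H]2C1(C)C
F2 | step 12 | cyclopropyl carbinol (cyclopropane C10–C11–C4, CO2Me on C11, free hydroxyl on C5) | CC(C)(C)[Si](C)(C)O[C@@H]1C[C@@H](O[Si](C)(C)C(C)(C)C)[C@@]2(C)C(C(=O)OC)[C@H]2[C@H](O)C1(C)C
F3 | step 12 | C5 mesylate of F2 | CC(C)(C)[Si](C)(C)O[C@@H]1C[C@@H](O[Si](C)(C)C(C)(C)C)[C@@]2(C)C(C(=O)OC)[C@H]2[C@H](OS(C)(=O)=O)C1(C)C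
F4 | step 14 | methyl 2,4-bis(TBSO)-8-(1-ethoxyvinyl)-1,5,5-trimethylbicyclo[4.1.1]octane-7-carboxylate (enol ether on C4 syn, CO2Me on C11 syn) | CC(C)(C)[Si](C)(C)O[C@@H]1C[C@@H](O[Si](C)(C)C(C)(C)C)[C@@]2(C)[C@@H](C(=O)OC)[C@H]([C@H]2C(=C)OCC)C1(C)C
F5 | step 14 | methyl 8-acetyl-2,4-bis(TBSO)-1,5,5-trimethylbicyclo[4.1.1]octane-7-carboxylate (acetyl on C4 syn) | CC(C)(C)[Si](C)(C)O[C@@H]1C[C@@H](O[Si](C)(C)C(C)(C)C)[C@@]2(C)[C@@H](C(=O)OC)[C@H]([C@H]2C(C)=O)C1(C)C
F6 | step 14 | methyl 8-acetyl-2,4-bis(TBSO)-1,5,5-trimethylbicyclo[4.1.1]octane-7-carboxylate (acetyl on C4 anti) | CC(C)(C)[Si](C)(C)O[C@@H]1C[C@@H](O[Si](C)(C)C(C)(C)C)[C@@]2(C)[C@@H](C(=O)OC)[C@H]([C@@H]2C(C)=O)C1(C)C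
F7 | step 16 | 8-acetyl-2,4-bis(TBSO)-1,5,5-trimethylbicyclo[4.1.1]octane-7-carbaldehyde (acetyl and formyl both anti) | CC(C)(C)[Si](C)(C)O[C@@H]1C[C@@H](O[Si](C)(C)C(C)(C)C)[C@@]2(C)[C@H](C=O)[C@H]([C@@H]2C(C)=O)C1(C)C
F8 | step 16 | 7,9-bis(TBSO)-15-norlongipin-1-en-3-one (C3 ketone, C1=C2) | CC(C)(C)[Si](C)(C)O[C@@H]1C[C@@H](O[Si](C)(C)C(C)(C)C)[C@@]2(C)[C@@H]3C=CC(=O)[C@H]2[C@@H]3C1(C)C
F9 | step 16 | 7,9-bis(TBSO)longipin-1-en-3-ol (tertiary allylic alcohol, C3 epimers) | CC(C)(C)[Si](C)(C)O[C@@H]1C[C@@H](O[Si](C)(C)C(C)(C)C)[C@@]2(C)[C@@H]3C=CC(C)(O)[C@H]2[C@@H]3C1(C)C
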